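**Retrosynthetic overview**
1. Remove the aryl TBDPS group at the end. Disconnect C5'–C6' (sp3–sp2) by a B-alkyl Suzuki coupling of an alkyl-9-BBN, made from 2-methyl-2-vinylchroman **6**, with the (E)-vinyl iodide **15** that carries the (R)-allylic alcohol.
2. The only ring, the chroman, and its quaternary C2 stereocentre are made together and first. The new step is a catalytic enantioselective oxa-[4+2] of the o-quinone methide from saligenin **4** with isoprene. The vinyl group becomes the C4'–C5' linker.
3. Build **15** from 4-pentyn-1-ol in five steps: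
   - Carboalumination/iodination sets the first E-alkene.
   - Oxidation gives the aldehyde.
   - A Wittig reaction with Ph3P=C(Me)CHO sets the second E-alkene.
   - Brown allylation sets C12' (R).
   - Cross-metathesis with 2-methyl-2-butene converts the allyl group to prenyl.
4. Ring order: the chroman is formed first, and all olefins are then built from acyclic pieces.

**Assumptions**
- Mono-silylation of **1** occurs at the unhindered C4-OH.
- (+)-Ipc2B-allyl (from (–)-α-pinene) adds to the Re face of enal **11** to give (R)-**13**.
- The IDPi enantiomer used is the one that furnishes (S)-**6**, which is the 2R centre of the target once the vinyl group becomes an alkyl chain (CIP priorities change).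

**Route**

**Step 1**
Reactants: **1** 2-methylhydroquinone
Product: **2** 4-(tert-butyldiphenylsilyloxy)-2-methylphenol
Conditions: TBDPSCl (1.05 equiv), imidazole, DMF, 0 °C → rt
Reagents that add atoms: TBDPSCl, CC(C)(C)[Si](Cl)(c1ccccc1)c1ccccc1
Why: The bulky silyl chloride reacts at the less hindered C4-OH, leaving the OH flanked by the methyl group free (silyl protection).

**Step 2**
Reactants: **2**
Product: **3** 5-(TBDPSO)-2-hydroxy-3-methylbenzaldehyde
Conditions: MgCl2, Et3N, (CH2O)n, MeCN, 80 °C
Reagents that add atoms: paraformaldehyde, C=O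
Why: Mg-phenoxide-directed ortho-formylation (Casnati–Skattebøl) can only occur at the single free ortho position, C6.

**Step 3**
Reactants: **3**
Product: **4** 4-(TBDPSO)-2-(hydroxymethyl)-6-methylphenol (saligenin)
Conditions: NaBH4, MeOH/THF, 0 °C, 30 min
Reagents that add atoms: none
Why: Chemoselective aldehyde reduction; the silyl ether and phenol are untouched.

**Step 4**
Reactants: **4**; **5** isoprene (2-methylbuta-1,3-diene)
Product: **6** (2S)-2,8-dimethyl-2-vinylchroman-6-yl TBDPS ether
Conditions: IDPi (5 mol %; the antipode that gives (S)-**6**), 4 Å MS, cyclohexane/CH2Cl2 (4:1, 0.02 M in **4**), isoprene (10 equiv), –20 °C, 72 h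
Reagents that add atoms: isoprene, C=C(C)C=C (reactant **5**); the catalyst adds no atoms.
Why: Proposed new method: the confined chiral Brønsted acid ionises the electron-rich saligenin to an H-bonded o-quinone-methide/benzylic cation–anion pair. Isoprene (an unactivated 2-substituted diene, not a styrene or enol ether) attacks through its isopropenyl CH2 terminus, giving a tertiary allyl cation. The phenol O then closes at the tertiary terminus (6-membered, avoiding an 8-membered ring) inside the chiral anion pocket, and that C–O bond formation sets the Me/vinyl quaternary ether stereocentre. The closest known reactions are chiral-acid o-QM [4+2] with enol ethers and chiral-acid hydroalkoxylation of unactivated alkenes.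

**Step 5**
Reactants: **7** 4-pentyn-1-ol
Product: **8** (E)-5-iodo-4-methylpent-4-en-1-ol
Conditions: Cp2ZrCl2 (20 mol %), AlMe3 (3 equiv), (CH2Cl)2, 0 °C → rt, 12 h; then I2, THF, –30 → 0 °C
Reagents that add atoms: trimethylaluminum, C[Al](C)C; iodine, II
Why: Negishi Zr-catalysed syn-methylalumination places Me on the internal carbon, so iodination gives the E-trisubstituted iodoalkene; the free OH is tolerated with excess AlMe3.

**Step 6**
Reactants: **8**
Product: **9** (E)-5-iodo-4-methylpent-4-enal
Conditions: Dess–Martin periodinane, NaHCO3, CH2Cl2, 0 °C → rt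
Reagents that add atoms: none
Why: Mild oxidation of a primary alcohol; the vinyl iodide is inert.

**Step 7**
Reactants: **9**; **10** 2-(triphenylphosphoranylidene)propanal
Product: **11** (2E,6E)-7-iodo-2,6-dimethylhepta-2,6-dienal
Conditions: toluene, 80 °C, 12 h
Reagents that add atoms: none beyond **10** (CC(C=O)=PPh3)
Why: A stabilised-ylide Wittig reaction gives the E-α-methyl enal with high selectivity, setting the C10'=C11' geometry.

**Step 8**
Reactants: **11**; **12** (+)-allyldiisopinocampheylborane (from (–)-α-pinene)
Product: **13** (4R,5E,9E)-10-iodo-5,9-dimethyldeca-1,5,9-trien-4-ol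
Conditions: Et2O, –78 °C, 2 h; then 3 M NaOH, 30% H2O2, 0 °C → rt
Reagents that add atoms: allyl group from **12**, C=CC[B]; hydrogen peroxide, OO (its O becomes the carbinol O)
Why: Brown asymmetric allylboration proceeds through a closed chair transition state with reagent-controlled 1,2-addition to the Re face, setting C12' (R); the enal is attacked 1,2, not 1,4.

**Step 9**
Reactants: **13**; **14** 2-methyl-2-butene
Product: **15** (5R,6E,10E)-11-iodo-2,6,10-trimethylundeca-2,6,10-trien-5-ol
Conditions: Hoveyda–Grubbs II (5 mol %), CH2Cl2, 40 °C, 12 h, 2-methyl-2-butene (20 equiv)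
Reagents that add atoms: 2-methyl-2-butene, CC=C(C)C (reactant **14**)
Why: Cross-metathesis converts the reactive terminal alkene to the prenyl group; the trisubstituted olefins, the vinyl iodide and the free OH are tolerated and the stereocentre is untouched.

**Step 10**
Reactants: **6**
Product: **16** alkyl-9-BBN derived from **6**, (2R)-2-[2-(9-BBN)ethyl]-2,8-dimethylchroman-6-yl TBDPS ether (in situ)
Conditions: 9-BBN (1.05 equiv), THF, 23 °C, 4 h
Reagents that add atoms: 9-BBN, B1C2CCCC1CCC2
Why: Anti-Markovnikov hydroboration of the terminal vinyl group, with no effect on C2.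

**Step 11**
Reactants: **16**; **15**
Product: **17** TBDPS ether of sargachromanol C
Conditions: PdCl2(dppf)·CH2Cl2 (10 mol %), K3PO4 (3 M aq., 3 equiv), THF/DMF (4:1), 23 °C, 12 h (one pot after Step 10)
Reagents that add atoms: none
Why: B-alkyl Suzuki–Miyaura coupling joins C5' and C6' with retention of the (E)-iodoalkene geometry; aqueous K3PO4 is mild enough for the aryl TBDPS ether and the free alcohol.

**Step 12**
Reactants: **17**
Product: **18** sargachromanol C
Conditions: TBAF (3 equiv), AcOH (3 equiv), THF, 0 → 23 °C, 4 h, under Ar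
Reagents that add atoms: none
Why: Fluoride cleaves the aryl silyl ether; AcOH buffering avoids base-mediated oxidation of the chromanol, and no centre is ionised.

**Compound list**

| No. | Name | SMILES | Role |
|---|---|---|---|
| 1 | 2-methylhydroquinone | Cc1cc(O)ccc1O | starting material |
| 2 | 4-(TBDPSO)-2-methylphenol | Cc1cc(O[Si](c2ccccc2)(c2ccccc2)C(C)(C)C)ccc1O | intermediate |
| 3 | 5-(TBDPSO)-2-hydroxy-3-methylbenzaldehyde | Cc1cc(O[Si](c2ccccc2)(c2ccccc2)C(C)(C)C)cc(C=O)c1O | intermediate |
| 4 | 4-(TBDPSO)-2-(hydroxymethyl)-6-methylphenol | Cc1cc(O[Si](c2ccccc2)(c2ccccc2)C(C)(C)C)cc(CO)c1O | intermediate |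
| 5 | isoprene | C=C(C)C=C | starting material |
| 6 | (2S)-2,8-dimethyl-2-vinylchroman-6-yl TBDPS ether | C=C[C@]1(C)CCc2cc(O[Si](c3ccccc3)(c3ccccc3)C(C)(C)C)cc(C)c2O1 | intermediate |
| 7 | 4-pentyn-1-ol | C#CCCCO | starting material |
| 8 | (E)-5-iodo-4-methylpent-4-en-1-ol | OCCC/C(C)=C/I | intermediate |
| 9 | (E)-5-iodo-4-methylpent-4-enal | O=CCC/C(C)=C/I | intermediate |
| 10 | 2-(triphenylphosphoranylidene)propanal | CC(C=O)=P(c1ccccc1)(c1ccccc1)c1ccccc1 | starting material |
| 11 | (2E,6E)-7-iodo-2,6-dimethylhepta-2,6-dienal | O=C/C(C)=C/CC/C(C)=C/I | intermediate |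
| 12 | (+)-allyldiisopinocampheylborane (Ipc from (–)-α-pinene; pinane stereo not drawn) | C=CCB(C1CC2CC(C1C)C2(C)C)C1CC2CC(C1C)C2(C)C | starting material |
| 13 | (4R,5E,9E)-10-iodo-5,9-dimethyldeca-1,5,9-trien-4-ol | C=CC[C@@H](O)/C(C)=C/CC/C(C)=C/I | intermediate |
| 14 | 2-methyl-2-butene | CC=C(C)C | starting material |
| 15 | (5R,6E,10E)-11-iodo-2,6,10-trimethylundeca-2,6,10-trien-5-ol | CC(C)=CC[C@@H](O)/C(C)=C/CC/C(C)=C/I | intermediate |
| 16 | (2R)-2-[2-(9-BBN)ethyl]-2,8-dimethylchroman-6-yl TBDPS ether | C1CCC2CCCC1B2CC[C@]1(C)CCc2cc(O[Si](c3ccccc3)(c3ccccc3)C(C)(C)C)cc(C)c2O1 | intermediate (in situ) |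
| 17 | TBDPS ether of sargachromanol C | CC(C)=CC[C@@H](O)/C(C)=C/CC/C(C)=C/CC[C@]1(C)CCc2cc(O[Si](c3ccccc3)(c3ccccc3)C(C)(C)C)cc(C)c2O1 | intermediate |
| 18 | sargachromanol C (2R,12'R) | CC(C)=CC[C@@H](O)/C(C)=C/CC/C(C)=C/CC[C@]1(C)CCc2cc(O)cc(C)c2O1 | target |

**Total steps:** 12.
**Longest linear sequence:** 7 steps. Both the 1 → 6 branch (Steps 1–4, 10–12) and the 7 → 15 branch (Steps 5–9, 11–12) are 7 steps long.

**Three steps most likely to fail**
1. **Step 4 (proposed new step).** Risks are isoprene oligomerisation, low ee from Me/vinyl discrimination, and re-ionisation of the tertiary allylic ether product under acid.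
   - Fallback: run a known racemic acid-catalysed o-QM/isoprene annulation (achiral phosphoric acid or Sc(OTf)3) to give (±)-6, then separate the enantiomers by preparative chiral SFC/HPLC to isolate (S)-6.
2. **Step 8.** The enantiofacial assignment or ee of the Brown allylation on the α-methyl dienal may be off.
   - Fallback: add allylMgBr to 11, oxidise to the ketone, and reduce it enantioselectively with an oxazaborolidine (CBS) catalyst, choosing the catalyst enantiomer that gives the 12'R carbinol.
3. **Step 11.** The B-alkyl Suzuki coupling carries a free allylic OH, a base-sensitive aryl silyl ether and a polyene, so yield or selectivity may suffer.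
   - Fallback: convert the vinyl group of 6 into the primary alkyl iodide (9-BBN, then oxidation, then I2/PPh3), make the alkylzinc (Zn, LiCl), and couple it with TES-protected 15 by Negishi coupling (Pd-PEPPSI), followed by global desilylation.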